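**Plan**

1. Germacrane numbering: carbocycle C1–C10 with C1=C10, C14H2OAc on C10, C15H3 on C4, lactone O6–C12(=O)–C11(=C13H2)–C7, glycolate on O8. Retrosynthetic cuts: C1–C2 (ring), then C6–C7 and C11–C13 together, then C7–C8, C9–C10 and C5–C6 within the two fragments.
2. Enabling feature: C7 is β to the C12 carbonyl and O8 sits on the γ-carbon C8. The lactone can therefore first be closed on O8 as a butenolide (O8–C12(=O)–C11=C7–C8), which takes a C6 acyl anion at C7 anti to the C9 arm and a one-carbon electrophile at C11.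
3. Forward: butenolide 13 (C7–C14 plus C1, alkenyl iodide) and dithiane 19 (C2–C6, C15) are joined with Me2N=CH2+ I− in one flask (step 10); no ring closes there.
4. The lactone is then moved from O8 to O6: Weinreb aminolysis frees O8–H, the dithiane is removed, an Evans–Tishchenko reduction sets C6 and places the protected glycolate on O8, and acid relactonises on O6.
5. The ten-membered ring is closed last at C1–C2 (9-BBN, then B-alkyl Suzuki–Miyaura coupling); C14 acetate, amine elimination to the C11=C13 methylene and PMB removal finish.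
6. Stereochemistry: C4 from (S)-3-bromo-2-methylpropan-1-ol; C8 from ligand-controlled alkynylation; C7 by attack anti to the C8 substituent; C6 by 1,3-anti hydride delivery from O8; C1=C10 geometry from anti-carbomagnesiation, retentive iododesilylation and stereoretentive coupling.

Key step: step 10

Assumption: aldehyde 26 is taken as a purchased reagent; the C11 configuration drawn for 23–33 is the expected one but is immaterial, since C11 ends as an sp2 carbon (TBS = tert-butyldimethylsilyl, PMB = 4-methoxybenzyl).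

**Route**

Step 1
Reactants: 1 3-(trimethylsilyl)prop-2-yn-1-ol; 2 allylmagnesium bromide
Product: 4 (2E)-2-[(trimethylsilyl)methylidene]pent-4-en-1-ol, via cyclic alkenylmagnesium alkoxide 3 (not isolated)
Conditions: 2 (3 equiv), Et2O, 0 °C → reflux; then H2O, 0 °C
Reagents that add atoms: none
Why: Hydroxyl-directed anti-carbomagnesiation of a propargylic alcohol, in which the magnesium alkoxide steers allyl to C10 and leaves magnesium on the silyl-bearing C1 in a five-membered chelate, so that protonolysis puts Me3Si cis to the allyl (C9) arm.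

Step 2
Reactants: 4 (2E)-2-[(trimethylsilyl)methylidene]pent-4-en-1-ol
Product: 5 tert-butyl(dimethyl){[(2E)-2-[(trimethylsilyl)methylidene]pent-4-en-1-yl]oxy}silane
Conditions: TBSCl, imidazole, CH2Cl2, 0 °C → rt
Reagents that add atoms: tert-butyldimethylsilyl chloride, CC(C)(C)[Si](C)(C)Cl
Why: Routine silylation of a primary alcohol, which keeps the C14 oxygen inert to the organometallic and oxidative steps that follow.

Step 3
Reactants: 5 tert-butyl(dimethyl){[(2E)-2-[(trimethylsilyl)methylidene]pent-4-en-1-yl]oxy}silane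
Product: 7 (3E)-3-[(TBS-oxy)methyl]-4-(trimethylsilyl)but-3-enal, via vicinal diol 6 (not isolated)
Conditions: OsO4 (2 mol %), NaIO4 (4 equiv), 2,6-lutidine, dioxane/H2O (3:1), 0 °C → rt; used at once
Reagents that add atoms: sodium periodate, [Na+].[O-]I(=O)(=O)=O
Why: Lemieux–Johnson cleavage, in which OsO4 should dihydroxylate the unhindered monosubstituted alkene faster than the trisubstituted alkene flanked by Me3Si and CH2OTBS, and periodate cleaves the diol to the C8 aldehyde.

Step 4
Reactants: 7 (3E)-3-[(TBS-oxy)methyl]-4-(trimethylsilyl)but-3-enal; 8 methyl propiolate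
Product: 10 methyl (4S,6E)-6-[(TBS-oxy)methyl]-4-hydroxy-7-(trimethylsilyl)hept-6-en-2-ynoate, via alkynylzinc reagent 9 (not isolated)
Conditions: Me2Zn (3 equiv), (R,R)-ProPhenol (20 mol %), Ph3P=O (40 mol %), toluene, 0 → 4 °C, slow addition of 7; then H2O
Reagents that add atoms: none
Why: Zinc/ProPhenol-catalysed enantioselective alkynylation of an aldehyde, in which the dinuclear zinc complex binds aldehyde and alkynylzinc and delivers the alkyne to one carbonyl face to set C8; the S sense is assigned by analogy with this ligand's reported alkynylations and would be checked by Mosher ester analysis, the (S,S) ligand being used if the sense is opposite.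

Step 5
Reactants: 10 methyl (4S,6E)-6-[(TBS-oxy)methyl]-4-hydroxy-7-(trimethylsilyl)hept-6-en-2-ynoate
Product: 12 (5S)-5-[(2E)-2-[(TBS-oxy)methyl]-3-(trimethylsilyl)prop-2-en-1-yl]furan-2(5H)-one, via Z-hydroxy enoate 11 (not isolated)
Conditions: H2 (1 atm), Pd/CaCO3 poisoned with Pb(OAc)2 (Lindlar catalyst), quinoline, EtOAc, rt; then CSA (cat.), CH2Cl2, rt
Reagents that add atoms: none
Why: Lindlar semihydrogenation gives the Z-enoate, whose C8 hydroxyl lies next to the ester and lactonises to the butenolide; the vinylsilane is inert to hydrogenation, which is why iodine is introduced only afterwards.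

Step 6
Reactants: 12 (5S)-5-[(2E)-2-[(TBS-oxy)methyl]-3-(trimethylsilyl)prop-2-en-1-yl]furan-2(5H)-one
Product: 13 (5S)-5-[(2E)-2-[(TBS-oxy)methyl]-3-iodoprop-2-en-1-yl]furan-2(5H)-one
Conditions: NIS (1.3 equiv), (CF3)2CHOH, 0 °C, 15 min; aqueous work-up
Reagents that add atoms: N-iodosuccinimide, O=C1CCC(=O)N1I
Why: Electrophilic ipso-iododesilylation of a vinylsilane, in which the β-silyl cation at tertiary C10 collapses with retention so that iodine replaces silicon cis to C9, while the electron-poor butenolide alkene does not react.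

Step 7
Reactants: 14 1,3-dithiane; 15 (2S)-3-bromo-2-methylpropan-1-ol
Product: 17 (2R)-3-(1,3-dithian-2-yl)-2-methylpropan-1-ol, via 2-lithio-1,3-dithiane 16 (not isolated)
Conditions: 14 (2.3 equiv), n-BuLi (2.2 equiv), THF, −30 °C, 2 h; then 15, −78 → 0 °C; H2O
Reagents that add atoms: none
Why: Corey–Seebach alkylation, in which the first equivalent of 16 deprotonates the hydroxyl (returning 14) and the second displaces the primary bromide by SN2 without touching the stereocentre.

Step 8
Reactants: 17 (2R)-3-(1,3-dithian-2-yl)-2-methylpropan-1-ol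
Product: 18 (2R)-3-(1,3-dithian-2-yl)-2-methylpropanal
Conditions: SO3·pyridine, DMSO, i-Pr2NEt, CH2Cl2, 0 °C
Reagents that add atoms: none
Why: Parikh–Doering oxidation stops at the aldehyde, leaves the dithiane sulfur atoms alone and, run cold with a hindered amine, should not epimerise C4.

Step 9
Reactants: 18 (2R)-3-(1,3-dithian-2-yl)-2-methylpropanal
Product: 19 2-[(2R)-2-methylbut-3-en-1-yl]-1,3-dithiane
Conditions: Ph3PCH3Br, KN(SiMe3)2, THF, 0 °C; then 18, −78 → 0 °C
Reagents that add atoms: methyltriphenylphosphonium bromide, C[P+](c1ccccc1)(c1ccccc1)c1ccccc1.[Br-]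
Why: Wittig methylenation with the salt-free ylide at low temperature installs C2=C3 without eroding the α-stereocentre, the dithiane C–H being too weakly acidic to interfere.

Step 10
Reactants: 19 2-[(2R)-2-methylbut-3-en-1-yl]-1,3-dithiane; 13 (5S)-5-[(2E)-2-[(TBS-oxy)methyl]-3-iodoprop-2-en-1-yl]furan-2(5H)-one; 20 N,N-dimethylmethyleneiminium iodide
Product: 23 (3S,4R,5S)-3-[(dimethylamino)methyl]-5-[(2E)-2-[(TBS-oxy)methyl]-3-iodoprop-2-en-1-yl]-4-{2-[(2R)-2-methylbut-3-en-1-yl]-1,3-dithian-2-yl}oxolan-2-one, via lithiated dithiane 21 (not isolated), via lithium lactone enolate 22 (not isolated)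
Conditions: 19 (1.2 equiv), n-BuLi (1.15 equiv), THF, −30 °C, 2 h; HMPA (4 equiv), −78 °C; 13 (1.0 equiv), −78 °C, 1 h; 20 (3 equiv), −78 → 0 °C
Reagents that add atoms: none
Why: Deprotonation of 19 gives the sulfur-stabilised carbanion 21, which in THF/HMPA adds as a solvent-separated ion pair to C7 of butenolide 13 (Michael addition), and the resulting lithium enolate 22 is aminomethylated at C11 by the iminium salt (Mannich reaction), so C6–C7 and C11–C13 form in one flask. The closest known chemistry is the tandem conjugate addition of 2-lithio-1,3-dithianes to 5-substituted furan-2(5H)-ones with capture of the enolate by a carbon electrophile. No ring is closed. C7 is set by attack on the face of the planar butenolide opposite the C9 arm on C8, and C11 by approach of the electrophile trans to the bulky dithianyl group on C7, which gives the trans,trans lactone. The step needs 1,4- rather than 1,2-addition, no γ-deprotonation and no lithium–iodine exchange: HMPA and the soft dithianyl anion favour conjugate attack at −78 °C, and n-BuLi is kept below one equivalent relative to 19 so that no alkyllithium meets the alkenyl iodide. The Mannich base also masks the later α-methylene group against the nucleophiles used downstream.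

Step 11
Reactants: 23 the trans,trans lactone of step 10
Product: 24 (2S,3R,4S,6E)-2-[(dimethylamino)methyl]-4-hydroxy-6-[(TBS-oxy)methyl]-7-iodo-N-methoxy-N-methyl-3-{2-[(2R)-2-methylbut-3-en-1-yl]-1,3-dithian-2-yl}hept-6-enamide
Conditions: MeNH(OMe)·HCl (5 equiv), AlMe3 (5 equiv), CH2Cl2, 0 °C → rt; aq. KNaC4H4O6
Reagents that add atoms: N,O-dimethylhydroxylamine hydrochloride, CNOC.Cl
Why: Aminolysis of the γ-lactone by the aluminium amide made from AlMe3 and the amine salt (Weinreb amide formation) frees O8–H while the dithiane still masks C6, so no second hydroxyl competes and no stereocentre is touched.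

Step 12
Reactants: 24 the hydroxy Weinreb amide of step 11
Product: 25 (2S,3R,4S,6E)-2-[(dimethylamino)methyl]-4-hydroxy-6-[(TBS-oxy)methyl]-7-iodo-N-methoxy-N-methyl-3-[(3R)-3-methylpent-4-enoyl]hept-6-enamide
Conditions: PhI(OCOCF3)2 (1.5 equiv), CF3CO2H (1.1 equiv), MeCN/H2O (9:1), 0 °C, 10 min; aq. NaHCO3
Reagents that add atoms: water, O
Why: Oxidative dethioacetalisation with a hypervalent iodine reagent is fast at 0 °C and spares alkenes, the alkenyl iodide and silyl ethers, the amine being shielded as its trifluoroacetate and the short contact time limiting relactonisation of the γ-hydroxy amide.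

Step 13
Reactants: 25 the β-hydroxy ketone of step 12; 26 [(4-methoxybenzyl)oxy]acetaldehyde
Product: 27 (2S,3S,4S,6E)-2-[(dimethylamino)methyl]-3-[(1S,3R)-1-hydroxy-3-methylpent-4-en-1-yl]-6-[(TBS-oxy)methyl]-7-iodo-1-[methoxy(methyl)amino]-1-oxohept-6-en-4-yl [(4-methoxybenzyl)oxy]acetate
Conditions: 26 (6 equiv), SmI2 (0.3 equiv), THF, −10 °C; used crude
Reagents that add atoms: none
Why: Evans–Tishchenko reduction, in which the samarium-bound hemiacetal formed from O8–H and aldehyde 26 delivers its hydride intramolecularly to the C6 ketone through a chair-like six-membered transition state, setting C6 1,3-anti to O8 and leaving the glycolyl unit as the ester on O8.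

Step 14
Reactants: 27 the hydroxy ester amide of step 13
Product: 28 (3S,4S,5S)-3-[(dimethylamino)methyl]-4-[(1S,3E)-3-[(TBS-oxy)methyl]-4-iodo-1-({[(4-methoxybenzyl)oxy]acetyl}oxy)but-3-en-1-yl]-5-[(2R)-2-methylbut-3-en-1-yl]oxolan-2-one
Conditions: CSA (2.2 equiv), CH2Cl2, 0 °C → rt; aq. NaHCO3
Reagents that add atoms: none
Why: Acid-catalysed lactonisation of a γ-hydroxy Weinreb amide (N→O acyl transfer with loss of MeNHOMe) now closes the lactone on O6, the only free hydroxyl, cis to the C8 arm as in the target, and acid rather than base is used to avoid O8→O6 migration of the glycolate.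

Step 15
Reactants: 28 the O6 lactone of step 14
Product: 30 (3S,3aS,4S,6E,10S,11aS)-6-[(TBS-oxy)methyl]-3-[(dimethylamino)methyl]-10-methyl-2-oxo-2,3,3a,4,5,8,9,10,11,11a-decahydrocyclodeca[b]furan-4-yl [(4-methoxybenzyl)oxy]acetate, via B-alkyl-9-BBN borane 29 (not isolated)
Conditions: 9-BBN (3 equiv), THF, 0 °C → rt; then slow addition to Pd(dppf)Cl2 (20 mol %), AsPh3 (40 mol %), Cs2CO3 (3 equiv), DMF/THF/H2O, 45 °C, 0.002 M
Reagents that add atoms: none
Why: 9-BBN hydroborates only the monosubstituted C2=C3 alkene with boron on C2, and the intramolecular B-alkyl Suzuki–Miyaura coupling with the C1 iodide under high dilution closes the ten-membered ring with retention of alkene geometry (C2 cis to C9), the cis disposition of the two chains on the lactone holding the reacting ends near each other.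

Step 16
Reactants: 30 the silyl-protected macrocycle of step 15
Product: 31 (3S,3aS,4S,6E,10S,11aS)-3-[(dimethylamino)methyl]-6-(hydroxymethyl)-10-methyl-2-oxo-2,3,3a,4,5,8,9,10,11,11a-decahydrocyclodeca[b]furan-4-yl [(4-methoxybenzyl)oxy]acetate
Conditions: HF·pyridine, pyridine, THF, 0 °C → rt
Reagents that add atoms: none
Why: Fluoride cleavage of the primary allylic silyl ether under buffered conditions leaves both ester linkages, the lactone and the PMB ether intact.

Step 17
Reactants: 31 the C14 alcohol of step 16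
Product: 32 (3S,3aS,4S,6E,10S,11aS)-6-[(acetyloxy)methyl]-3-[(dimethylamino)methyl]-10-methyl-2-oxo-2,3,3a,4,5,8,9,10,11,11a-decahydrocyclodeca[b]furan-4-yl [(4-methoxybenzyl)oxy]acetate
Conditions: Ac2O, pyridine, DMAP (cat.), CH2Cl2, 0 °C → rt
Reagents that add atoms: acetic anhydride, CC(=O)OC(C)=O
Why: Standard acylation of the primary allylic alcohol, placed after the coupling so that no allylic acetate is exposed to zerovalent palladium.

Step 18
Reactants: 32 the C14 acetate of step 17
Product: 34 (3aS,4S,6E,10S,11aS)-6-[(acetyloxy)methyl]-10-methyl-3-methylidene-2-oxo-2,3,3a,4,5,8,9,10,11,11a-decahydrocyclodeca[b]furan-4-yl [(4-methoxybenzyl)oxy]acetate, via trimethylammonium iodide 33 (not isolated)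
Conditions: MeI (10 equiv), THF, rt; then aq. NaHCO3/CH2Cl2, rt
Reagents that add atoms: none
Why: Exhaustive methylation of the Mannich base followed by E1cB (Hofmann-type) loss of trimethylamine unveils the α-methylene lactone under conditions that the acetate and glycolate esters tolerate, and the C11 stereocentre disappears.

Step 19
Reactants: 34 the PMB-protected α-methylene lactone of step 18
Product: 35 (3aS,4S,6E,10S,11aS)-6-[(acetyloxy)methyl]-10-methyl-3-methylidene-2-oxo-2,3,3a,4,5,8,9,10,11,11a-decahydrocyclodeca[b]furan-4-yl hydroxyacetate (target)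
Conditions: DDQ (1.5 equiv), CH2Cl2/pH 7 buffer (10:1), 0 °C → rt
Reagents that add atoms: none
Why: Oxidative cleavage of the p-methoxybenzyl ether by DDQ via the benzylic oxocarbenium ion frees the glycolate hydroxyl, and it is run only after the amine is gone because DDQ oxidises tertiary amines.

**Compound list**

1 | 3-(trimethylsilyl)prop-2-yn-1-ol | C[Si](C)(C)C#CCO | starting material
2 | allylmagnesium bromide | C=CC[Mg]Br | starting material
3 | 4-(prop-2-en-1-yl)-3-(trimethylsilyl)-2,5-dihydro-1,2-oxamagnesole (cyclic alkenylmagnesium alkoxide) | C=CCC1=C([Si](C)(C)C)[Mg]OC1 | intermediate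
4 | (2E)-2-[(trimethylsilyl)methylidene]pent-4-en-1-ol | C=CC/C(CO)=C\[Si](C)(C)C | intermediate
5 | tert-butyl(dimethyl){[(2E)-2-[(trimethylsilyl)methylidene]pent-4-en-1-yl]oxy}silane | C=CC/C(CO[Si](C)(C)C(C)(C)C)=C\[Si](C)(C)C | intermediate
6 | (4E)-4-[(TBS-oxy)methyl]-5-(trimethylsilyl)pent-4-ene-1,2-diol (both C2 epimers) | OCC(O)C/C(CO[Si](C)(C)C(C)(C)C)=C\[Si](C)(C)C | intermediate
7 | (3E)-3-[(TBS-oxy)methyl]-4-(trimethylsilyl)but-3-enal | O=CC/C(CO[Si](C)(C)C(C)(C)C)=C\[Si](C)(C)C | intermediate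
8 | methyl propiolate | C#CC(=O)OC | starting material
9 | methyl 3-(methylzincio)prop-2-ynoate | C[Zn]C#CC(=O)OC | intermediate
10 | methyl (4S,6E)-6-[(TBS-oxy)methyl]-4-hydroxy-7-(trimethylsilyl)hept-6-en-2-ynoate | COC(=O)C#C[C@@H](O)C/C(CO[Si](C)(C)C(C)(C)C)=C\[Si](C)(C)C | intermediate
11 | methyl (2Z,4S,6E)-6-[(TBS-oxy)methyl]-4-hydroxy-7-(trimethylsilyl)hepta-2,6-dienoate | COC(=O)/C=C\[C@@H](O)C/C(CO[Si](C)(C)C(C)(C)C)=C\[Si](C)(C)C | intermediate
12 | (5S)-5-[(2E)-2-[(TBS-oxy)methyl]-3-(trimethylsilyl)prop-2-en-1-yl]furan-2(5H)-one | O=C1C=C[C@H](C/C(CO[Si](C)(C)C(C)(C)C)=C\[Si](C)(C)C)O1 | intermediate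
13 | (5S)-5-[(2E)-2-[(TBS-oxy)methyl]-3-iodoprop-2-en-1-yl]furan-2(5H)-one | O=C1C=C[C@H](C/C(CO[Si](C)(C)C(C)(C)C)=C\I)O1 | intermediate
14 | 1,3-dithiane | C1CSCSC1 | starting material
15 | (2S)-3-bromo-2-methylpropan-1-ol | OC[C@H](C)CBr | starting material
16 | 2-lithio-1,3-dithiane | [Li]C1SCCCS1 | intermediate
17 | (2R)-3-(1,3-dithian-2-yl)-2-methylpropan-1-ol | OC[C@H](C)CC1SCCCS1 | intermediate
18 | (2R)-3-(1,3-dithian-2-yl)-2-methylpropanal | O=C[C@H](C)CC1SCCCS1 | intermediate
19 | 2-[(2R)-2-methylbut-3-en-1-yl]-1,3-dithiane | C=C[C@H](C)CC1SCCCS1 | intermediate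
20 | N,N-dimethylmethyleneiminium iodide | C=[N+](C)C.[I-] | starting material
21 | 2-lithio-2-[(2R)-2-methylbut-3-en-1-yl]-1,3-dithiane | [Li]C1(C[C@@H](C)C=C)SCCCS1 | intermediate
22 | lithium enolate of the 4,5-trans conjugate adduct (lithium 2-oxido-4,5-dihydrofuran, C7 dithianyl, C8 iodoalkenyl arm) | [Li]OC1=C[C@@H](C2(C[C@@H](C)C=C)SCCCS2)[C@H](C/C(CO[Si](C)(C)C(C)(C)C)=C\I)O1 | intermediate
23 | (3S,4R,5S)-3-[(dimethylamino)methyl]-5-[(2E)-2-[(TBS-oxy)methyl]-3-iodoprop-2-en-1-yl]-4-{2-[(2R)-2-methylbut-3-en-1-yl]-1,3-dithian-2-yl}oxolan-2-one | O=C1O[C@@H](C/C(CO[Si](C)(C)C(C)(C)C)=C\I)[C@H](C2(C[C@@H](C)C=C)SCCCS2)[C@H]1CN(C)C | intermediate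
24 | (2S,3R,4S,6E)-2-[(dimethylamino)methyl]-4-hydroxy-6-[(TBS-oxy)methyl]-7-iodo-N-methoxy-N-methyl-3-{2-[(2R)-2-methylbut-3-en-1-yl]-1,3-dithian-2-yl}hept-6-enamide | CON(C)C(=O)[C@H](CN(C)C)[C@@H](C1(C[C@@H](C)C=C)SCCCS1)[C@@H](O)C/C(CO[Si](C)(C)C(C)(C)C)=C\I | intermediate
25 | (2S,3R,4S,6E)-2-[(dimethylamino)methyl]-4-hydroxy-6-[(TBS-oxy)methyl]-7-iodo-N-methoxy-N-methyl-3-[(3R)-3-methylpent-4-enoyl]hept-6-enamide | CON(C)C(=O)[C@H](CN(C)C)[C@@H](C(=O)C[C@@H](C)C=C)[C@@H](O)C/C(CO[Si](C)(C)C(C)(C)C)=C\I | intermediate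
26 | [(4-methoxybenzyl)oxy]acetaldehyde | O=CCOCc1ccc(OC)cc1 | starting material
27 | (2S,3S,4S,6E)-2-[(dimethylamino)methyl]-3-[(1S,3R)-1-hydroxy-3-methylpent-4-en-1-yl]-6-[(TBS-oxy)methyl]-7-iodo-1-[methoxy(methyl)amino]-1-oxohept-6-en-4-yl [(4-methoxybenzyl)oxy]acetate | CON(C)C(=O)[C@H](CN(C)C)[C@@H]([C@@H](O)C[C@@H](C)C=C)[C@@H](OC(=O)COCc1ccc(OC)cc1)C/C(CO[Si](C)(C)C(C)(C)C)=C\I | intermediate
28 | (3S,4S,5S)-3-[(dimethylamino)methyl]-4-[(1S,3E)-3-[(TBS-oxy)methyl]-4-iodo-1-({[(4-methoxybenzyl)oxy]acetyl}oxy)but-3-en-1-yl]-5-[(2R)-2-methylbut-3-en-1-yl]oxolan-2-one | O=C1O[C@@H](C[C@@H](C)C=C)[C@@H]([C@@H](OC(=O)COCc2ccc(OC)cc2)C/C(CO[Si](C)(C)C(C)(C)C)=C\I)[C@H]1CN(C)C | intermediate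
29 | B-alkyl-9-borabicyclo[3.3.1]nonane of 28 (boron on C2 of the former vinyl group) | O=C1O[C@@H](C[C@@H](C)CCB2C3CCCC2CCC3)[C@@H]([C@@H](OC(=O)COCc2ccc(OC)cc2)C/C(CO[Si](C)(C)C(C)(C)C)=C\I)[C@H]1CN(C)C | intermediate
30 | (3S,3aS,4S,6E,10S,11aS)-6-[(TBS-oxy)methyl]-3-[(dimethylamino)methyl]-10-methyl-2-oxo-2,3,3a,4,5,8,9,10,11,11a-decahydrocyclodeca[b]furan-4-yl [(4-methoxybenzyl)oxy]acetate | CN(C)C[C@H]1C(=O)O[C@H]2C[C@@H](C)CC/C=C(/CO[Si](C)(C)C(C)(C)C)C[C@H](OC(=O)COCc3ccc(OC)cc3)[C@@H]12 | intermediate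
31 | (3S,3aS,4S,6E,10S,11aS)-3-[(dimethylamino)methyl]-6-(hydroxymethyl)-10-methyl-2-oxo-2,3,3a,4,5,8,9,10,11,11a-decahydrocyclodeca[b]furan-4-yl [(4-methoxybenzyl)oxy]acetate | CN(C)C[C@H]1C(=O)O[C@H]2C[C@@H](C)CC/C=C(/CO)C[C@H](OC(=O)COCc3ccc(OC)cc3)[C@@H]12 | intermediate
32 | (3S,3aS,4S,6E,10S,11aS)-6-[(acetyloxy)methyl]-3-[(dimethylamino)methyl]-10-methyl-2-oxo-2,3,3a,4,5,8,9,10,11,11a-decahydrocyclodeca[b]furan-4-yl [(4-methoxybenzyl)oxy]acetate | CN(C)C[C@H]1C(=O)O[C@H]2C[C@@H](C)CC/C=C(/COC(C)=O)C[C@H](OC(=O)COCc3ccc(OC)cc3)[C@@H]12 | intermediate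
33 | trimethylammonium iodide of 32 (N-methylated Mannich base) | C[N+](C)(C)C[C@H]1C(=O)O[C@H]2C[C@@H](C)CC/C=C(/COC(C)=O)C[C@H](OC(=O)COCc3ccc(OC)cc3)[C@@H]12.[I-] | intermediate
34 | (3aS,4S,6E,10S,11aS)-6-[(acetyloxy)methyl]-10-methyl-3-methylidene-2-oxo-2,3,3a,4,5,8,9,10,11,11a-decahydrocyclodeca[b]furan-4-yl [(4-methoxybenzyl)oxy]acetate | C=C1C(=O)O[C@H]2C[C@@H](C)CC/C=C(/COC(C)=O)C[C@H](OC(=O)COCc3ccc(OC)cc3)[C@@H]12 | intermediate
35 | (3aS,4S,6E,10S,11aS)-6-[(acetyloxy)methyl]-10-methyl-3-methylidene-2-oxo-2,3,3a,4,5,8,9,10,11,11a-decahydrocyclodeca[b]furan-4-yl hydroxyacetate | C=C1C(=O)O[C@H]2C[C@@H](C)CC/C=C(/COC(C)=O)C[C@H](OC(=O)CO)[C@@H]12 | target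

**Step count**

Total: 19 steps. Longest linear sequence: 16 steps (steps 1–6, 10–19); the dithiane branch (steps 7–9) joins at step 10.

**Steps most likely to fail, with fallbacks**

Step 15. Closure of a ten-membered ring by cross-coupling may lose to protodeboronation of the alkylborane or to intermolecular coupling. The ring would then be closed by olefin metathesis instead. Setting out from 28, Stille coupling with tributyl(vinyl)stannane (Pd(PPh3)4, CuI, CsF, DMF, rt) replaces iodine by vinyl with retention and gives the triene lactone F1. Ring-closing metathesis of its camphorsulfonate salt (second-generation Grubbs catalyst RuCl2(H2IMes)(PCy3)(=CHPh), toluene, 80 °C, high dilution) joins the new vinyl carbon to C3 with loss of ethene and gives the ten-membered cyclic 1,3-diene F2. Diimide (2-nitrobenzenesulfonohydrazide, Et3N, CH2Cl2, rt) should then saturate the disubstituted C2=C3 bond in preference to the trisubstituted C1=C10 bond, and the route is rejoined at 30.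

Step 10. Carbonyl attack, γ-deprotonation of the butenolide, or proton transfer to the enolate before it meets the sparingly soluble iminium salt could erode the one-flask union. The two bonds would then be made in separate operations. Setting out from 13 and 19, the conjugate addition alone (21 in THF/HMPA, −78 °C) is quenched cold with AcOH to give the 4,5-trans lactone F3. Its enolate is regenerated with LiN(i-Pr)2 (THF, −78 °C) and aminomethylated with 20, a standard α-aminomethylation of a lactone enolate trans to the C7 substituent, which comes back to the route at 23.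

Step 13. Relactonisation of the γ-hydroxy amide on O8, or binding of the samarium catalyst by the amide and amine, may outrun hydride transfer. Esterification and reduction would then be separated. Setting out from 24, O8 is acylated with [(4-methoxybenzyl)oxy]acetic acid (EDC·HCl, DMAP, CH2Cl2) to give the dithiane ester F4. Dethioacetalisation as in step 12 gives the β-acyloxy ketone F5. Corey–Bakshi–Shibata reduction ((R)-2-methyl-CBS-oxazaborolidine, catecholborane, toluene, −78 °C), with C7 as the large and C5 as the small ketone substituent, would set C6 under reagent control and return to the route at 27.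

**Further compounds**

F1 | step 15 | (3S,4S,5S)-4-[(1S,3E)-3-[(TBS-oxy)methyl]-1-({[(4-methoxybenzyl)oxy]acetyl}oxy)hexa-3,5-dien-1-yl]-3-[(dimethylamino)methyl]-5-[(2R)-2-methylbut-3-en-1-yl]oxolan-2-one | O=C1O[C@@H](C[C@@H](C)C=C)[C@@H]([C@@H](OC(=O)COCc2ccc(OC)cc2)C/C(CO[Si](C)(C)C(C)(C)C)=C\C=C)[C@H]1CN(C)C
F2 | step 15 | (3S,3aS,4S,6E,10R,11aS)-6-[(TBS-oxy)methyl]-3-[(dimethylamino)methyl]-10-methyl-2-oxo-2,3,3a,4,5,10,11,11a-octahydrocyclodeca[b]furan-4-yl [(4-methoxybenzyl)oxy]acetate (C8=C9 geometry immaterial) | CN(C)C[C@H]1C(=O)O[C@H]2C[C@@H](C)C=C/C=C(/CO[Si](C)(C)C(C)(C)C)C[C@H](OC(=O)COCc3ccc(OC)cc3)[C@@H]12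
F3 | step 10 | (4R,5S)-5-[(2E)-2-[(TBS-oxy)methyl]-3-iodoprop-2-en-1-yl]-4-{2-[(2R)-2-methylbut-3-en-1-yl]-1,3-dithian-2-yl}oxolan-2-one | O=C1C[C@@H](C2(C[C@@H](C)C=C)SCCCS2)[C@H](C/C(CO[Si](C)(C)C(C)(C)C)=C\I)O1
F4 | step 13 | (2S,3R,4S,6E)-6-[(TBS-oxy)methyl]-2-[(dimethylamino)methyl]-7-iodo-1-[methoxy(methyl)amino]-3-{2-[(2R)-2-methylbut-3-en-1-yl]-1,3-dithian-2-yl}-1-oxohept-6-en-4-yl [(4-methoxybenzyl)oxy]acetate | CON(C)C(=O)[C@H](CN(C)C)[C@@H](C1(C[C@@H](C)C=C)SCCCS1)[C@@H](OC(=O)COCc1ccc(OC)cc1)C/C(CO[Si](C)(C)C(C)(C)C)=C\I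
F5 | step 13 | (2S,3R,4S,6E)-6-[(TBS-oxy)methyl]-2-[(dimethylamino)methyl]-7-iodo-1-[methoxy(methyl)amino]-3-[(3R)-3-methylpent-4-enoyl]-1-oxohept-6-en-4-yl [(4-methoxybenzyl)oxy]acetate | CON(C)C(=O)[C@H](CN(C)C)[C@@H](C(=O)C[C@@H](C)C=C)[C@@H](OC(=O)COCc1ccc(OC)cc1)C/C(CO[Si](C)(C)C(C)(C)C)=C\I
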